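**Retrosynthetic overview**
- Ring labels: upper unit A (benzo), B (aryl), C (pyran); lower unit D (benzo), E (aryl), F (pyran). The strategy rests on ring F, where H-2, H-3 and H-4 lie on one face (2-aryl, 3-OH and 4-OH all cis), and on ring C, which repeats the same cis 2R,3R pair. This is the pattern left by syn addition of hydrogen to one face of a flat 3-oxygenated chromen-4-one.
- Last disconnection: the C4(ring C)–C6(ring D) bond, formed when the free phenolic monomer captures an upper-unit C4 cation released from a 4β-benzylsulfanyl derivative. Both halves are the same all-cis 7,8,4'-trihydroxyflavan-3,4-diol.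
- The monomer is traced to an achiral tetra-O-benzyl flavonol by one enantioselective hydrogenation of C2=C3 and C4=O (three C–H bonds, three stereocentres).
- Ring order: the benzo and aryl rings are bought (gallacetophenone, 4-benzyloxybenzaldehyde). The pyran ring is closed once at the achiral stage by O1–C2 bond formation (Algar–Flynn–Oyamada), saturated in the key step, and the two units are joined last.

Key step: step 5

Assumption: the (R,R) antipode of the NHC ligand is taken as the one that hydrogenates the face leading to 2R,3R,4R; if the sense proves opposite, the (S,S) antipode is used and nothing else changes.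
Remark: SINpEt·HBF4 is 1,3-bis[1-(1-naphthyl)ethyl]-4,5-dihydroimidazolium tetrafluoroborate, the precursor of the chiral NHC.

**Step 1**
Reactants: 1 gallacetophenone (2,3,4-trihydroxyacetophenone); 2 benzyl bromide (2.1 equiv)
Product: 3 3,4-bis(benzyloxy)-2-hydroxyacetophenone
Conditions: K2CO3 (2.2 equiv), acetone, reflux
Reagents that add atoms: none
Why: Williamson etherification under carbonate, in which the 4-OH (para to the acetyl) and the 3-OH are alkylated while the 2-OH, held in a strong hydrogen bond to the carbonyl, should stay free when only two equivalents of halide are offered.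

**Step 2**
Reactants: 3 3,4-bis(benzyloxy)-2-hydroxyacetophenone; 4 4-(benzyloxy)benzaldehyde
Product: 6 2'-hydroxy-3',4',4-tris(benzyloxy)chalcone (E), via aldol adduct 5 (not isolated)
Conditions: KOH (aq., excess), EtOH, rt to 50 °C; then dilute HCl
Reagents that add atoms: none
Why: Claisen–Schmidt condensation, in which the methyl ketone enolate adds to the non-enolisable aldehyde and the aldol adduct loses water in the same basic medium to give the conjugated E-enone under thermodynamic control.

**Step 3**
Reactants: 6 2'-hydroxy-3',4',4-tris(benzyloxy)chalcone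
Product: 8 7,8,4'-tris(benzyloxy)flavonol, via racemic trans-dihydroflavonol 7 (not isolated)
Conditions: H2O2 (30% aq.), NaOH (aq.), MeOH–THF, 0 °C to rt; then dilute HCl
Reagents that add atoms: hydrogen peroxide, OO
Why: Algar–Flynn–Oyamada reaction, in which alkaline hydroperoxide oxidises the enone while the 2'-phenoxide attacks the β-carbon, closing ring C through the O1–C2 bond and placing O-3; the dihydroflavonol is dehydrogenated in the same pot to the achiral flavonol, and no 6'-substituent is present to favour an aurone.

**Step 4**
Reactants: 8 7,8,4'-tris(benzyloxy)flavonol; 2 benzyl bromide (1.2 equiv)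
Product: 9 3,7,8,4'-tetrakis(benzyloxy)flavone
Conditions: K2CO3, DMF, 60 °C
Reagents that add atoms: none
Why: Williamson O-benzylation of the acidic enolic 3-OH, which removes the chelating 3-hydroxy-4-oxo unit that could bind and deactivate the hydrogenation catalyst.

**Step 5**
Reactants: 9 3,7,8,4'-tetrakis(benzyloxy)flavone
Product: 11 (2R,3R,4R)-3,7,8,4'-tetra-O-benzylteracacidin (all-cis 3,7,8-tris(benzyloxy)-2-[4-(benzyloxy)phenyl]chroman-4-ol), via (2R,3S)-cis-3-benzyloxyflavanone 10 (not isolated)
Conditions: Ru(cod)(2-methylallyl)2 (5 mol%), (R,R)-SINpEt·HBF4 (10 mol%), KOtBu (10 mol%), n-hexane, 70 °C (catalyst formation); then 9, toluene, H2 (100 bar), 40 °C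
Reagents that add atoms: none
Why: Proposed new method: the chiral Ru bis(NHC) hydride is expected to bind one face of the flat benzopyranone and add H2 syn across the tetrasubstituted C2=C3 enol ether bond, giving the kinetic 2,3-cis flavanone 10 (aryl equatorial, benzyloxy axial), whose C4 carbonyl is then reduced from the same face, anti to the axial 3-OBn, so that H-2, H-3 and H-4 end up on one face. The closest known reaction types are the Ru–NHC-catalysed asymmetric hydrogenation of flavones and chromones to cis-flavan-4-ols and the heterogeneous hydrogenation of flavonol ethers to racemic all-cis flavan-3,4-diols; the extrapolation is enantiofacial control on a 3-alkoxy, tetrasubstituted C2=C3 bond. No ring is closed; ring C is only saturated. C2 and C3 are set by the ligand-controlled choice of olefin face together with syn addition, and C4 is set by the substrate (hydride delivery anti to the axial 3-OBn, reinforced by the catalyst remaining on the same face). The step needs enantiofacial selectivity and all-syn diastereoselectivity; the substrate supplies a planar achiral ring C with its chelating 3-OH capped, and the low-base apolar medium should let ketone reduction outrun C3 epimerisation or retro-oxa-Michael opening of 10. The benzyl ethers and arene rings should not be touched by this homogeneous catalyst.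

**Step 6**
Reactants: 11 (2R,3R,4R)-3,7,8,4'-tetra-O-benzylteracacidin
Product: 12 (2R,3R,4R)-teracacidin (epioritin-4α-ol; (2R,3R,4R)-2-(4-hydroxyphenyl)chromane-3,4,7,8-tetrol)
Conditions: H2 (1 atm), Pd(OH)2/C, acid-free EtOAc–THF, rt; stopped after uptake of 4 equiv H2
Reagents that add atoms: none
Why: Catalytic hydrogenolysis of benzyl ethers, in which the four O-benzyl bonds should cleave in acid-free solvent well before the C4 benzylic hydroxyl (whose reductive loss needs acid-assisted ionisation), with no stereocentre involved.

**Step 7**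
Reactants: 12 (2R,3R,4R)-teracacidin; 13 phenylmethanethiol (10 equiv)
Product: 14 4β-benzylsulfanylepioritin ((2R,3S,4S)-4-(benzylsulfanyl)-2-(4-hydroxyphenyl)chromane-3,7,8-triol)
Conditions: AcOH, EtOH, 60 °C, Ar
Reagents that add atoms: none
Why: Acid-catalysed thiolysis (SN1), in which the protonated 4-OH leaves as water to give the benzylic cation stabilised by the para 7-OH and the ring oxygen, and the excess thiol traps this planar cation on the β face, anti to the quasi-axial 3-OH of the 2,3-cis ring, to give the 3,4-trans (4β) sulfide as is general for epi-configured flavan-4-yl cations.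

**Step 8**
Reactants: 14 4β-benzylsulfanylepioritin; 12 (2R,3R,4R)-teracacidin (4 equiv, surplus recovered)
Product: 15 epioritin-(4β→6)-epioritin-4α-ol (target)
Conditions: AgBF4 (2.5 equiv), THF, 0 °C, dark, Ar; then aq. NaHCO3
Reagents that add atoms: none
Why: Friedel–Crafts-type interflavanyl coupling under thiophilic activation, in which Ag+ removes the benzylsulfanyl group to give the same C4 cation and the benzo ring of free 12 captures it at C6 (ortho to 7-OH and para to the ring oxygen, whereas C5 is peri-hindered) on the β face anti to the 3-OH, setting the upper C4 as S (4β) and leaving the five stereocentres from step 5 untouched.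

**Compound list**
1 | gallacetophenone (2,3,4-trihydroxyacetophenone) | CC(=O)c1ccc(O)c(O)c1O | starting material
2 | benzyl bromide | BrCc1ccccc1 | starting material
3 | 3,4-bis(benzyloxy)-2-hydroxyacetophenone | CC(=O)c1ccc(OCc2ccccc2)c(OCc2ccccc2)c1O | intermediate
4 | 4-(benzyloxy)benzaldehyde | O=Cc1ccc(OCc2ccccc2)cc1 | starting material
5 | aldol adduct, racemic 3-[4-(benzyloxy)phenyl]-1-[3,4-bis(benzyloxy)-2-hydroxyphenyl]-3-hydroxypropan-1-one (not isolated) | O=C(CC(O)c1ccc(OCc2ccccc2)cc1)c1ccc(OCc2ccccc2)c(OCc2ccccc2)c1O | intermediate
6 | 2'-hydroxy-3',4',4-tris(benzyloxy)chalcone (E) | O=C(/C=C/c1ccc(OCc2ccccc2)cc1)c1ccc(OCc2ccccc2)c(OCc2ccccc2)c1O | intermediate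
7 | racemic trans-7,8,4'-tris(benzyloxy)dihydroflavonol (2R*,3R*; one enantiomer drawn; not isolated) | O=C1c2ccc(OCc3ccccc3)c(OCc3ccccc3)c2O[C@H](c2ccc(OCc3ccccc3)cc2)[C@H]1O | intermediate
8 | 7,8,4'-tris(benzyloxy)flavonol | O=c1c(O)c(-c2ccc(OCc3ccccc3)cc2)oc2c(OCc3ccccc3)c(OCc3ccccc3)ccc12 | intermediate
9 | 3,7,8,4'-tetrakis(benzyloxy)flavone | O=c1c(OCc2ccccc2)c(-c2ccc(OCc3ccccc3)cc2)oc2c(OCc3ccccc3)c(OCc3ccccc3)ccc12 | intermediate
10 | (2R,3S)-2,3-cis-3,7,8-tris(benzyloxy)-2-[4-(benzyloxy)phenyl]chroman-4-one (not isolated) | O=C1c2ccc(OCc3ccccc3)c(OCc3ccccc3)c2O[C@H](c2ccc(OCc3ccccc3)cc2)[C@@H]1OCc1ccccc1 | intermediate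
11 | (2R,3R,4R)-3,7,8,4'-tetra-O-benzylteracacidin (all-cis) | c1ccccc1COc1ccc2c(c1OCc1ccccc1)O[C@H](c1ccc(OCc3ccccc3)cc1)[C@H](OCc1ccccc1)[C@@H]2O | intermediate
12 | (2R,3R,4R)-teracacidin (epioritin-4α-ol) | Oc1ccc2c(c1O)O[C@H](c1ccc(O)cc1)[C@H](O)[C@@H]2O | intermediate
13 | phenylmethanethiol | SCc1ccccc1 | starting material
14 | 4β-benzylsulfanylepioritin, (2R,3S,4S) | Oc1ccc([C@H]2Oc3c(ccc(O)c3O)[C@H](SCc3ccccc3)[C@H]2O)cc1 | intermediate
15 | epioritin-(4β→6)-epioritin-4α-ol; upper unit 2R,3R,4S, lower unit 2R,3R,4R | Oc1ccc([C@H]2Oc3c(ccc(O)c3O)[C@H](c3cc4c(c(O)c3O)O[C@H](c3ccc(O)cc3)[C@H](O)[C@@H]4O)[C@H]2O)cc1 | target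

**Step count**
Total: 8 steps. Longest linear sequence: 8 steps (1 to 15); compound 12 is used twice, as the precursor of 14 and as the nucleophile in step 8.

**Steps most likely to fail**

Step 5 (Proposed new method). The hindered tetrasubstituted 3-benzyloxy C2=C3 bond may be hydrogenated slowly or with poor enantiofacial discrimination. The reaction may also stall at the ketone, so that C3 epimerises or the ring opens by retro-oxa-Michael elimination before C4 is reduced. The fallback uses known chemistry and sets out from 9. Heterogeneous syn hydrogenation (H2 under pressure, W-4 Raney Ni, a grade of low hydrogenolysis activity, EtOH–dioxane) is the classical conversion of flavonol ethers into all-cis flavan-3,4-diols and should give racemic all-cis 3,7,8,4'-tetra-O-benzylteracacidin F1. The enantiomers would be separated by preparative chromatography on an amylose tris(3,5-dimethylphenylcarbamate) stationary phase, and the 2R,3R,4R enantiomer, assigned by the chiroptical data of the teracacidin derived from it, is 11, where the route is rejoined.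

Step 6. The activated benzylic C4 hydroxyl (para to O-7) may be lost reductively while the slower aliphatic 3-O-benzyl ether is still being cleaved, so that ring C ends up as a flavan-3-ol. The fallback sets out from 11 and takes the sensitive hydroxyl out of play during hydrogenolysis. Oxidation with Dess–Martin periodinane (NaHCO3-buffered CH2Cl2) gives ketone 10, now isolated. Hydrogenolysis (H2, Pd(OH)2/C, EtOAc) should then give (2R,3S)-2,3-cis-3,7,8,4'-tetrahydroxyflavanone F2 without any benzylic C–O bond at C4 to cleave. Reduction with NaBH4 in EtOH at 0 °C, with hydride entering anti to the axial 3-OH, should return the all-cis diol 12, where the route is rejoined.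

Step 8. The C4 cation may be captured at C5 or at a phenolic oxygen in place of C6. The thioether may also act as its own nucleophile, and the 4-OH of the product may ionise, so that chains grow. The fallback sets out from 11 and differentiates the two halves by protection. Lewis-acid thiolysis of 11 (BnSH, BF3·OEt2, CH2Cl2, −20 °C) should give 4β-benzylsulfanyl-3,7,8,4'-tetra-O-benzylepioritin F3, whose benzylated benzo ring is a poor nucleophile. AgBF4-promoted coupling of F3 with excess free 12 in THF should give 3,7,8,4'-tetra-O-benzylepioritin-(4β→6)-epioritin-4α-ol F4, which is easily separated from polar 12. Hydrogenolysis of F4 (H2, Pd(OH)2/C, acid-free EtOAc–THF) then comes back to the route at 15.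

**Further compounds**
F1 | step 5 | racemic all-cis 3,7,8,4'-tetra-O-benzylteracacidin (both enantiomers) | c1ccccc1COc1ccc2c(c1OCc1ccccc1)O[C@H](c1ccc(OCc3ccccc3)cc1)[C@H](OCc1ccccc1)[C@@H]2O.c1ccccc1COc1ccc2c(c1OCc1ccccc1)O[C@@H](c1ccc(OCc3ccccc3)cc1)[C@@H](OCc1ccccc1)[C@H]2O
F2 | step 6 | (2R,3S)-2,3-cis-3,7,8,4'-tetrahydroxyflavanone | O=C1c2ccc(O)c(O)c2O[C@H](c2ccc(O)cc2)[C@@H]1O
F3 | step 8 | 4β-benzylsulfanyl-3,7,8,4'-tetra-O-benzylepioritin, (2R,3S,4S) | c1ccccc1COc1ccc([C@H]2Oc3c(ccc(OCc4ccccc4)c3OCc3ccccc3)[C@H](SCc3ccccc3)[C@H]2OCc2ccccc2)cc1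
F4 | step 8 | 3,7,8,4'-tetra-O-benzylepioritin-(4β→6)-epioritin-4α-ol | c1ccccc1COc1ccc([C@H]2Oc3c(ccc(OCc4ccccc4)c3OCc3ccccc3)[C@H](c3cc4c(c(O)c3O)O[C@H](c3ccc(O)cc3)[C@H](O)[C@@H]4O)[C@H]2OCc2ccccc2)cc1
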